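**Retrosynthetic overview**

- The target is cut at the C5 ester oxygen, and at the tert-butyl ester and silyl ether that mask it, into a hydroxy lactone carrying the acrylate arm and a silyl-protected (2E,4E,6R,11S)-11-hydroxy-4,6-dimethyldodeca-2,4-dienoic acid.
- Feature: with the lactone numbered O1, C2(=O), C3=C4, C5, C6 and the acrylic acid arm C7=C8–C9, the neighbouring oxygen-bearing carbons C5 and C6 each carry one alkene carbon (C4 and C7). The core is therefore a concealed (3S,4S)-hexa-1,5-diene-3,4-diol, C2-symmetric and available from L-tartrate.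
- Key disconnections: C3=C4 (ring-closing metathesis of the diol mono-acrylate) and C7=C8 (cross-metathesis with tert-butyl acrylate), both in one flask.
- Side chain: C2'=C3' by Horner–Wadsworth–Emmons, C4'=C5' by Wittig, C9'–C10' by Grignard opening of (S)-propylene oxide, with C6' taken from (R)-citronellene.
- Ring order: the six-membered lactone is the only ring and is closed in the key step; both ring stereocentres are in place before it.

Key step: step 4

Assumption: the commercial acetonide of dimethyl L-tartrate serves as the tartrate building block, and (R)-citronellene and (S)-propylene oxide are taken as enantiomerically pure.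

**Route**

Step 1
Reactants: 1 dimethyl (4R,5R)-2,2-dimethyl-1,3-dioxolane-4,5-dicarboxylate
Product: 3 (4S,5S)-4,5-diethenyl-2,2-dimethyl-1,3-dioxolane, via bis-aluminium hemiacetal 2 (not isolated)
Conditions: i-Bu2AlH (2.1 equiv), toluene, −78 °C; then Ph3P=CH2 (from Ph3PCH3Br, KOt-Bu, THF), −78 °C → rt
Reagents that add atoms: methyltriphenylphosphonium bromide (methylene carbon, through its ylide), C[P+](c1ccccc1)(c1ccccc1)c1ccccc1.[Br-]
Why: At −78 °C i-Bu2AlH should stop at the tetrahedral aluminium hemiacetal 2, which releases each aldehyde group only as the ylide consumes it (one-pot partial ester reduction and Wittig methylenation), so the epimerisable dialdehyde is never free and both stereocentres are carried over from tartrate unchanged.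

Step 2
Reactants: 3 (4S,5S)-4,5-diethenyl-2,2-dimethyl-1,3-dioxolane
Product: 4 (3S,4S)-hexa-1,5-diene-3,4-diol
Conditions: 1 M HCl, THF, rt
Reagents that add atoms: none
Why: Acid-catalysed hydrolysis of the isopropylidene acetal should free the diol without touching either C–O stereocentre, and the water-soluble diol is easily freed of residual phosphine oxide.

Step 3
Reactants: 4 (3S,4S)-hexa-1,5-diene-3,4-diol; 5 acryloyl chloride
Product: 7 (3S,4S)-4-hydroxyhexa-1,5-dien-3-yl prop-2-enoate, via stannylene acetal 6 (not isolated)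
Conditions: Bu2SnO (1.05 equiv), toluene, reflux (Dean–Stark); then 5 (1.0 equiv), 0 °C
Reagents that add atoms: none
Why: Tin-mediated mono-acylation of a 1,2-diol through its dibutylstannylene acetal transfers one acyl group only, and because the two hydroxyls of the C2-symmetric diol are homotopic a single mono-acrylate should result, for which acyl migration is degenerate.

Step 4
Reactants: 7 (3S,4S)-4-hydroxyhexa-1,5-dien-3-yl prop-2-enoate; 8 tert-butyl acrylate
Product: 10 tert-butyl (E)-3-[(2S,3S)-3-hydroxy-6-oxo-3,6-dihydro-2H-pyran-2-yl]prop-2-enoate, via vinyl lactone 9 (not isolated)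
Conditions: RuCl2(=CHPh)(PCy3)(H2IMes) (second-generation Grubbs catalyst, 5 mol %), 1,4-benzoquinone (10 mol %), CH2Cl2 (0.01 M), 40 °C; then 8 (10 equiv), concentrated to ca. 0.1 M, further catalyst (5 mol %), 40 °C
Reagents that add atoms: none
Why: The ruthenium benzylidene exchanges onto a terminal vinyl group, and the alkylidene on the vinyl next to the free C5 hydroxyl adds across the acrylate C=C through a ruthenacyclobutane that cycloreverts with loss of ethene, forming C3=C4 and the lactone by ring-closing metathesis; the same catalyst then joins the remaining C6 vinyl group to tert-butyl acrylate by cross-metathesis, again with loss of ethene. The closest known reactions are the ring-closing metathesis of acrylates of homoallylic alcohols to 5,6-dihydropyran-2-ones and the cross-metathesis of oxygen-substituted allylic vinyl groups with acrylates, run here as a one-pot sequence. The single ring is closed as a six-membered ring by metathesis between the acrylate terminus (C3) and the vinyl carbon C4, the cis C3=C4 bond lying inside the ring. No stereocentre is made: C5 and C6 come unchanged from tartrate, and the new C7=C8 bond should be E because olefin exchange is reversible until the conjugated trans enoate, the thermodynamic product of acrylate cross-metathesis, is reached. The step needs six-ring over five-ring closure and cross-metathesis at the C6 vinyl only; the first should hold because the acyloxy-bearing vinyl could close onto its own acrylate only to a butenolide, which acrylates form sluggishly, while the free allylic hydroxyl speeds loading of ruthenium on the C5-side vinyl, and the second because tert-butyl acrylate is added only after that vinyl has been consumed by ring closure.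

Step 5
Reactants: 11 (R)-3,7-dimethylocta-1,6-diene
Product: 13 (R)-4-methylhex-5-en-1-ol, via aldehyde 12 (not isolated)
Conditions: O3, CH2Cl2/MeOH, Sudan Red 7B end-point, −78 °C; then NaBH4, −78 °C → rt
Reagents that add atoms: ozone, [O-][O+]=O
Why: Chemoselective ozonolysis, since ozone attacks the electron-rich trisubstituted alkene much faster than the monosubstituted vinyl group and the dye marks one equivalent, with NaBH4 work-up reducing aldehyde 12 in the same flask; the stereocentre is not involved.

Step 6
Reactants: 13 (R)-4-methylhex-5-en-1-ol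
Product: 14 (R)-6-bromo-3-methylhex-1-ene
Conditions: CBr4, PPh3, CH2Cl2, 0 °C
Reagents that add atoms: carbon tetrabromide, BrC(Br)(Br)Br
Why: Appel bromination of a primary alcohol under neutral conditions, which leaves the alkene and the remote stereocentre untouched.

Step 7
Reactants: 14 (R)-6-bromo-3-methylhex-1-ene; 15 (S)-2-methyloxirane
Product: 17 (2S,7R)-7-methylnon-8-en-2-ol, via Grignard reagent 16 (not isolated)
Conditions: Mg, THF, 25–40 °C; then CuI (10 mol %), 15, −30 → 0 °C; aq. NH4Cl
Reagents that add atoms: none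
Why: Copper-catalysed SN2 opening of the terminal epoxide by the primary Grignard reagent occurs at the unsubstituted carbon, so the C–O stereocentre of (S)-propylene oxide is untouched and becomes the (S)-carbinol centre; only minor radical cyclisation is expected when the hex-5-enyl Grignard reagent is formed.

Step 8
Reactants: 17 (2S,7R)-7-methylnon-8-en-2-ol
Product: 18 triethyl{[(2S,7R)-7-methylnon-8-en-2-yl]oxy}silane
Conditions: Et3SiCl, imidazole, CH2Cl2, 0 °C → rt
Reagents that add atoms: chlorotriethylsilane, CC[Si](Cl)(CC)CC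
Why: Standard silyl ether protection of a secondary alcohol, the triethylsilyl group being chosen because it leaves under the same acid that cleaves the tert-butyl ester in step 14.

Step 9
Reactants: 18 triethyl{[(2S,7R)-7-methylnon-8-en-2-yl]oxy}silane
Product: 20 (2R,7S)-2-methyl-7-(triethylsilyloxy)octanal, via ozonide 19 (not isolated)
Conditions: O3, CH2Cl2, −78 °C; then PPh3, −78 °C → rt
Reagents that add atoms: ozone, [O-][O+]=O
Why: Ozonolysis of the only remaining alkene with neutral reductive work-up of ozonide 19 gives the α-methyl aldehyde without epimerising the adjacent stereocentre; the aldehyde is used at once.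

Step 10
Reactants: 20 (2R,7S)-2-methyl-7-(triethylsilyloxy)octanal
Product: 21 (2E,4R,9S)-2,4-dimethyl-9-(triethylsilyloxy)dec-2-enal
Conditions: Ph3P=C(CH3)CHO, toluene, 90 °C
Reagents that add atoms: 2-(triphenylphosphoranylidene)propanal, CC(C=O)=P(c1ccccc1)(c1ccccc1)c1ccccc1
Why: Wittig olefination with the stabilised formyl ylide should give the (E)-trisubstituted enal, and the weakly basic ylide should not epimerise the α-stereocentre.

Step 11
Reactants: 21 (2E,4R,9S)-2,4-dimethyl-9-(triethylsilyloxy)dec-2-enal
Product: 22 ethyl (2E,4E,6R,11S)-4,6-dimethyl-11-(triethylsilyloxy)dodeca-2,4-dienoate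
Conditions: (EtO)2P(O)CH2CO2Et, NaH, THF, 0 °C → rt
Reagents that add atoms: triethyl phosphonoacetate, CCOC(=O)CP(=O)(OCC)OCC
Why: Horner–Wadsworth–Emmons olefination of the enal with the phosphonoacetate anion should give the (2E)-alkene and so complete the (2E,4E)-dienoate.

Step 12
Reactants: 22 ethyl (2E,4E,6R,11S)-4,6-dimethyl-11-(triethylsilyloxy)dodeca-2,4-dienoate
Product: 23 (2E,4E,6R,11S)-4,6-dimethyl-11-(triethylsilyloxy)dodeca-2,4-dienoic acid
Conditions: LiOH, THF/MeOH/H2O, rt; then 0.5 M HCl to pH 4–5, 0 °C
Reagents that add atoms: lithium hydroxide (hydroxide oxygen), [Li+].[OH-]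
Why: Saponification of the ethyl ester, which the secondary triethylsilyl ether should tolerate at room temperature together with a cold, mildly acidic work-up.

Step 13
Reactants: 10 tert-butyl (E)-3-[(2S,3S)-3-hydroxy-6-oxo-3,6-dihydro-2H-pyran-2-yl]prop-2-enoate; 23 (2E,4E,6R,11S)-4,6-dimethyl-11-(triethylsilyloxy)dodeca-2,4-dienoic acid
Product: 24 (2S,3S)-2-[(E)-3-tert-butoxy-3-oxoprop-1-en-1-yl]-6-oxo-3,6-dihydro-2H-pyran-3-yl (2E,4E,6R,11S)-4,6-dimethyl-11-(triethylsilyloxy)dodeca-2,4-dienoate
Conditions: DCC, DMAP (0.2 equiv), CH2Cl2, 0 °C → rt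
Reagents that add atoms: none
Why: Steglich esterification, in which the acylpyridinium derived from 23 acylates the secondary allylic alcohol with retention at C5, and catalytic DMAP at low temperature should spare the base-sensitive lactone.

Step 14
Reactants: 24 (2S,3S)-2-[(E)-3-tert-butoxy-3-oxoprop-1-en-1-yl]-6-oxo-3,6-dihydro-2H-pyran-3-yl (2E,4E,6R,11S)-4,6-dimethyl-11-(triethylsilyloxy)dodeca-2,4-dienoate
Product: 25 (E)-3-[(2S,3S)-3-{[(2E,4E,6R,11S)-11-hydroxy-4,6-dimethyldodeca-2,4-dienoyl]oxy}-6-oxo-3,6-dihydro-2H-pyran-2-yl]prop-2-enoic acid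
Conditions: CF3CO2H/CH2Cl2/H2O (10:10:1), 0 °C → rt
Reagents that add atoms: none
Why: Acidolysis should cleave the tert-butyl ester through the tert-butyl cation and hydrolyse the triethylsilyl ether, while the lactone, the allylic ester flanked by electron-poor alkenes and the conjugated diene are expected to be stable to cold aqueous CF3CO2H.

**Compound list**

1 | dimethyl (4R,5R)-2,2-dimethyl-1,3-dioxolane-4,5-dicarboxylate (acetonide of dimethyl L-tartrate) | COC(=O)[C@@H]1OC(C)(C)O[C@H]1C(=O)OC | starting material
2 | (4R,5R)-4,5-bis[(diisobutylalumanyloxy)(methoxy)methyl]-2,2-dimethyl-1,3-dioxolane (masked dialdehyde, hemiacetal carbons undefined, not isolated) | COC(O[Al](CC(C)C)CC(C)C)[C@@H]1OC(C)(C)O[C@H]1C(OC)O[Al](CC(C)C)CC(C)C | intermediate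
3 | (4S,5S)-4,5-diethenyl-2,2-dimethyl-1,3-dioxolane | C=C[C@@H]1OC(C)(C)O[C@H]1C=C | intermediate
4 | (3S,4S)-hexa-1,5-diene-3,4-diol | C=C[C@H](O)[C@@H](O)C=C | intermediate
5 | acryloyl chloride | C=CC(Cl)=O | starting material
6 | (4S,5S)-2,2-dibutyl-4,5-diethenyl-1,3,2-dioxastannolane (not isolated) | C=C[C@@H]1O[Sn](CCCC)(CCCC)O[C@H]1C=C | intermediate
7 | (3S,4S)-4-hydroxyhexa-1,5-dien-3-yl prop-2-enoate | C=C[C@H](O)[C@@H](OC(=O)C=C)C=C | intermediate
8 | tert-butyl acrylate | C=CC(=O)OC(C)(C)C | starting material
9 | (5S,6S)-6-ethenyl-5-hydroxy-5,6-dihydro-2H-pyran-2-one (not isolated) | O[C@H]1C=CC(=O)O[C@H]1C=C | intermediate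
10 | tert-butyl (E)-3-[(2S,3S)-3-hydroxy-6-oxo-3,6-dihydro-2H-pyran-2-yl]prop-2-enoate | O[C@H]1C=CC(=O)O[C@H]1/C=C/C(=O)OC(C)(C)C | intermediate
11 | (R)-3,7-dimethylocta-1,6-diene ((R)-citronellene) | C=C[C@H](C)CCC=C(C)C | starting material
12 | (R)-4-methylhex-5-enal (not isolated) | C=C[C@H](C)CCC=O | intermediate
13 | (R)-4-methylhex-5-en-1-ol | C=C[C@H](C)CCCO | intermediate
14 | (R)-6-bromo-3-methylhex-1-ene | C=C[C@H](C)CCCBr | intermediate
15 | (S)-2-methyloxirane ((S)-propylene oxide) | C[C@H]1CO1 | starting material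
16 | [(R)-4-methylhex-5-en-1-yl]magnesium bromide (not isolated) | C=C[C@H](C)CCC[Mg]Br | intermediate
17 | (2S,7R)-7-methylnon-8-en-2-ol | C=C[C@H](C)CCCC[C@H](C)O | intermediate
18 | triethyl{[(2S,7R)-7-methylnon-8-en-2-yl]oxy}silane | C=C[C@H](C)CCCC[C@H](C)O[Si](CC)(CC)CC | intermediate
19 | 3-[(2R,7S)-7-(triethylsilyloxy)octan-2-yl]-1,2,4-trioxolane (ozonide, ring carbon undefined, not isolated) | O1OC(OC1)[C@H](C)CCCC[C@H](C)O[Si](CC)(CC)CC | intermediate
20 | (2R,7S)-2-methyl-7-(triethylsilyloxy)octanal | O=C[C@H](C)CCCC[C@H](C)O[Si](CC)(CC)CC | intermediate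
21 | (2E,4R,9S)-2,4-dimethyl-9-(triethylsilyloxy)dec-2-enal | O=C/C(C)=C/[C@H](C)CCCC[C@H](C)O[Si](CC)(CC)CC | intermediate
22 | ethyl (2E,4E,6R,11S)-4,6-dimethyl-11-(triethylsilyloxy)dodeca-2,4-dienoate | CCOC(=O)/C=C/C(C)=C/[C@H](C)CCCC[C@H](C)O[Si](CC)(CC)CC | intermediate
23 | (2E,4E,6R,11S)-4,6-dimethyl-11-(triethylsilyloxy)dodeca-2,4-dienoic acid | OC(=O)/C=C/C(C)=C/[C@H](C)CCCC[C@H](C)O[Si](CC)(CC)CC | intermediate
24 | (2S,3S)-2-[(E)-3-tert-butoxy-3-oxoprop-1-en-1-yl]-6-oxo-3,6-dihydro-2H-pyran-3-yl (2E,4E,6R,11S)-4,6-dimethyl-11-(triethylsilyloxy)dodeca-2,4-dienoate | CC(/C=C/C(=O)O[C@H]1C=CC(=O)O[C@H]1/C=C/C(=O)OC(C)(C)C)=C\[C@H](C)CCCC[C@H](C)O[Si](CC)(CC)CC | intermediate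
25 | (E)-3-[(2S,3S)-3-{[(2E,4E,6R,11S)-11-hydroxy-4,6-dimethyldodeca-2,4-dienoyl]oxy}-6-oxo-3,6-dihydro-2H-pyran-2-yl]prop-2-enoic acid (CNP0107712.2) | CC(/C=C/C(=O)O[C@H]1C=CC(=O)O[C@H]1/C=C/C(=O)O)=C\[C@H](C)CCCC[C@H](C)O | target

**Count**

Total steps: 14. Longest linear sequence: 10 steps (steps 5 to 14, from 11). The core branch (steps 1 to 4) joins at step 13.

**Steps most likely to fail**

Step 4. The cross-metathesis stage may stall on the oxygen-flanked, acceptor-like C6 vinyl group while the ruthenium methylidene decays. Ruthenium hydrides may also isomerise the free allylic alcohol, or closure to the five-membered lactone may compete. Fallback: setting out from 7, only the ring closure is run (same catalyst, dilute CH2Cl2, 40 °C) and 9 is isolated. Its terminal vinyl group is then cleaved selectively with ozone (CH2Cl2, −78 °C, dye end-point, then PPh3), since the conjugated ring alkene reacts far more slowly, to give (2R,3S)-3-hydroxy-6-oxo-3,6-dihydro-2H-pyran-2-carbaldehyde F1. This aldehyde is treated without storage with Ph3P=CHCO2t-Bu in CH2Cl2 at 0 °C; the E-selective Wittig olefination returns to the route at 10.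

Step 13. Acylation of the hindered allylic hydroxyl by a conjugated acid may be slow. Rearrangement of the activated acid to the N-acylurea, DMAP-induced elimination of the C5 oxygen towards a 2-pyranone, or translactonisation could then take over. Fallback: setting out from 10, the hydroxyl is first acylated with the small diethylphosphonoacetic acid and DCC without DMAP, giving tert-butyl (E)-3-[(2S,3S)-3-{[2-(diethoxyphosphoryl)acetyl]oxy}-6-oxo-3,6-dihydro-2H-pyran-2-yl]prop-2-enoate F2. A Masamune–Roush Horner–Wadsworth–Emmons reaction of this phosphonate with enal 21 (LiCl, i-Pr2NEt, MeCN, 0 °C → rt) then builds C2'=C3' on the core and comes back to the route at 24. Steps 11 and 12 are not needed in this variant.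

Step 14. The acid needed for the tert-butyl ester may trifluoroacetylate the freed alcohol, transesterify or open the lactone, or isomerise the diene before both groups are off. Fallback: the tert-butyl ester is avoided altogether. Setting out from 9 (isolated after the ring-closing stage of step 4) and acid 23, Steglich esterification (DCC, DMAP, CH2Cl2, 0 °C) gives (2S,3S)-2-ethenyl-6-oxo-3,6-dihydro-2H-pyran-3-yl (2E,4E,6R,11S)-4,6-dimethyl-11-(triethylsilyloxy)dodeca-2,4-dienoate F3. Cross-metathesis of its vinyl group with acrylic acid, using the second-generation Hoveyda–Grubbs catalyst RuCl2(=CH-C6H4-2-O-i-Pr)(H2IMes) in CH2Cl2 at 40 °C, should give (E)-3-[(2S,3S)-3-{[(2E,4E,6R,11S)-4,6-dimethyl-11-(triethylsilyloxy)dodeca-2,4-dienoyl]oxy}-6-oxo-3,6-dihydro-2H-pyran-2-yl]prop-2-enoic acid F4. The di- and trisubstituted alkenes of the side chain are expected to stay out of the metathesis. Mild removal of the silyl group (AcOH/THF/H2O, rt) comes back to the route at 25.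

**Further compounds**

F1 | step 4 | (2R,3S)-3-hydroxy-6-oxo-3,6-dihydro-2H-pyran-2-carbaldehyde | O[C@H]1C=CC(=O)O[C@H]1C=O
F2 | step 13 | tert-butyl (E)-3-[(2S,3S)-3-{[2-(diethoxyphosphoryl)acetyl]oxy}-6-oxo-3,6-dihydro-2H-pyran-2-yl]prop-2-enoate | CCOP(=O)(OCC)CC(=O)O[C@H]1C=CC(=O)O[C@H]1/C=C/C(=O)OC(C)(C)C
F3 | step 14 | (2S,3S)-2-ethenyl-6-oxo-3,6-dihydro-2H-pyran-3-yl (2E,4E,6R,11S)-4,6-dimethyl-11-(triethylsilyloxy)dodeca-2,4-dienoate | CC(/C=C/C(=O)O[C@H]1C=CC(=O)O[C@H]1C=C)=C\[C@H](C)CCCC[C@H](C)O[Si](CC)(CC)CC
F4 | step 14 | (E)-3-[(2S,3S)-3-{[(2E,4E,6R,11S)-4,6-dimethyl-11-(triethylsilyloxy)dodeca-2,4-dienoyl]oxy}-6-oxo-3,6-dihydro-2H-pyran-2-yl]prop-2-enoic acid | CC(/C=C/C(=O)O[C@H]1C=CC(=O)O[C@H]1/C=C/C(=O)O)=C\[C@H](C)CCCC[C@H](C)O[Si](CC)(CC)CC
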